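## The problem

The target is a trans-fused hydroazulene. In guaiane numbering the five-membered ring is C1–C2–C3–C4–C5 and the seven-membered ring is C1–C10–C9–C8–C7–C6–C5. In the usual guaiane drawing it is 1αH,5βH, with a 3α,4α-epoxide, a β-isopropyl group on C7 cis to the β-isovanillate on C8, and a C10 carbinol (OH α, CH3 β). All seven stereocentres lie on the bicycle.

They can be linked to one control element. The tertiary C10 hydroxyl is cis to H1, 1,3-trans to the C8 oxygen and on the same face as the epoxide, so it can direct a hydrogenation (C1), a hydride delivery (C8) and an epoxidation (C3, C4). C5 can be equilibrated while C4 is a ketone, and C7 can follow from C8. The real task is therefore to make the C10 carbinol in one absolute configuration.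

The trisubstituted epoxide (acid), the tertiary alcohol and the aryl ester with its free phenol (base, oxidants) will not survive rough treatment, so epoxide and phenol are released last.

The enabling feature is that the seven-membered ring carries isopropyl (C7), oxygen (C8) and methyl (C10) in exactly the pattern of thymol, with C1 para to the oxygen. The ring is a thymol ring plus the single carbon C5, and C1 and C5 are bridged by the chain C2–C3–C4.

## Retrosynthesis

**Epoxide and phenol (28 ⇒ 27 ⇒ 26).** The two C–O bonds of the epoxide and the O–Si bond of the phenol silyl ether are cut last. An earlier epoxide would not survive enolate, triflate or acid steps. Alkene 26 has two stereocentres fewer, and its free C10 hydroxyl should deliver the oxidant to the α face. The forward steps need face selectivity and a desilylation that spares epoxide and ester.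

**C4 methyl (26 ⇒ 24 ⇒ 22).** The C4–CH3 bond is cut to enol triflate 24 and ketone 22. Kinetic enolisation at C3 fixes the alkene position, which dehydration of a C4 carbinol would not. The C4 ketone of 22 also lets C5 settle into the trans fusion. The C10 hydroxyl is masked as trimethylsilyl ether 23 only for the enolate step.

**Ring-fusion and C7 hydrogens, ester (22 ⇒ 20 ⇒ 16 + 19).** The C–H bonds at C1, C5 and C7 and the ester C–O bond are cut. In dienone 20 the C10 hydroxyl (α) and the C8 aroyloxy group (β) mark the same face for hydrogen delivery. Acylating before hydrogenating removes the C8 hydroxyl as a competing director. Diol 16 has only two stereocentres and acid 19 is isovanillic acid 17 with the phenol silylated.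

**C8 carbinol (16 ⇒ 15).** The C8–H bond is cut to hydroxy dienedione 15, whose single stereocentre is C10. An intramolecular hydride delivery from the C10 hydroxyl gives the 1,3-trans diol and leaves the C4 ketone alone.

**C10 carbinol (15 ⇒ 13 ⇒ 12 ⇒ 11).** The C10–O bond is traced to the 1α,10α-epoxide 13, opened by β-elimination once C4 is a ketone. The epoxide comes from β,γ-enone 12 by delivery from a temporary C4 hydroxyl. 12 is the hydrolysed form of dienol ether 11, and 11 is the reduction product of azulenone 10. The chain C5 → C4 → C10 passes the configuration of the one labile centre of the key step into the permanent C10 carbinol. The alternative of setting the configuration by a late asymmetric ketone reduction meets two competing ketones and no fixed reference centre.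

**Seven-membered ring (10 ⇒ 8).** The bonds C5–C1 and C5–C6 are cut. This turns the bicycle into an arene with a diazoketone side chain, with every skeletal carbon except the C4 methyl in place and the C8 oxygen as a methyl ether. The forward reaction must add the carbenoid to the unsubstituted ortho bond and do so enantioselectively.

**Side chain (8 ⇒ 6 ⇒ 5 ⇒ 3 ⇒ 2 ⇒ 1, with 4).** The diazoketone comes from acid 6. Acid 6 comes from cinnamic acid 5, made from aldehyde 3 and malonic acid 4. Aldehyde 3 comes from thymol 1 through its methyl ether 2 by para-formylation. All steps are standard aromatic and homologation chemistry.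

## Roads not taken

**Alternative 1:** The cut is at C1–C10 and C5–C6, the two bonds joining the five-membered ring to the rest.
- **Forward step:** a copper-catalysed asymmetric conjugate addition of an alkoxyvinyl nucleophile to cyclopentenone A1 with a chiral phosphoramidite, the enolate being alkylated in the same flask by allylic bromide A2, would give the trans-disubstituted cyclopentanone A3.
- **Merits:** the trans relationship of C1 and C5 and the absolute configuration come kinetically from one catalytic step on two very cheap compounds. In this respect it is better than the chosen plan, which reaches the trans fusion only by equilibration next to the C4 ketone and draws its absolute configuration from a carbenoid addition of untested selectivity on this arene.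
- **Weak points:** A3 has no seven-membered ring and lacks C8 altogether. The ring would have to be closed later by a C–C bond formation on a flexible chain, and C7, C8 and C10 set without ring control. Enantioselective copper catalysis is well established for alkyl nucleophiles, less so for alkoxyvinyl ones, and enolate trapping with allylic halides is often sluggish.
- **Comparison:** the chosen plan delivers both rings with the C8 oxygen and the C10 methyl in place six steps from thymol.

**Alternative 2:** The cut is at C8–C9.
- **Forward step:** a dialkylaluminium chloride would promote a type 2 carbonyl-ene closure of aldehyde A4, giving the bicyclic alcohol A5 with the C8 hydroxyl and an exocyclic methylene on C10.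
- **Merits:** A5 is closer to the target than any intermediate of the chosen route at a comparable point. The trans fusion, the C3=C4 alkene with its methyl, C7 and the C8 carbinol are present, and the absolute configuration could come from the chiral pool. On endgame length this road is better.
- **Weak points:** A4 already holds three stereocentres, one of them (C7) epimerisable next to the aldehyde, and would need about as many steps as the whole chosen route. Ene closures to seven-membered rings are slower than to six. The two alkenes of A5 must later be told apart, and the C10 carbinol would be made last, with no group to direct it.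
- **Comparison:** the chosen plan offers short access to the skeleton and a C10 carbinol that is made first and then directs the other centres.

**Alternative 3:** The cut is at C4–C5 and C1–C2.
- **Forward step:** a chiral phosphine would catalyse the [3+2] annulation of allenoate A6 with E-enone A7 to cyclopentene A8, with C1 and C5 trans and the alkene at C3=C4.
- **Merits:** it is convergent, catalytic and enantioselective, and the C3=C4 alkene is in place from the start, where the chosen plan needs three steps (silylation, triflation, coupling).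
- **Weak points:** the ester carbon on C4 must be taken down to a methyl group. Regioisomeric annulation is a known side path. The seven-membered ring is still open, and closing it between the acetyl methyl and the alkene terminus needs prior functionalisation of both. C7, C8 and C10 are again set on an open chain.
- **Comparison:** the chosen plan accepts a longer functional-group endgame in exchange for forming the seven-membered ring, its substituent pattern and the five-membered ring in a single step.

Key step: step 6

Assumption: α/β refer to the usual guaiane drawing (target 1αH,5βH). The (R,R)-ligand in step 6 stands for whichever antipode gives the C4/C5 relative configuration of 11 that leads to (10R)-15; if the sense of induction in step 6 or the face of hydride attack in step 7 is the reverse, the other antipode is used.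

## Route

Step 1
Reactants: 1 thymol
Product: 2 thymol methyl ether (1-isopropyl-2-methoxy-4-methylbenzene)
Conditions: MeI, K2CO3, acetone, reflux
Reagents that add atoms: iodomethane, CI
Why: Williamson ether synthesis on a phenol; the methyl ether later becomes the masked C8 ketone.

Step 2
Reactants: 2 thymol methyl ether
Product: 3 5-isopropyl-4-methoxy-2-methylbenzaldehyde
Conditions: Cl2CHOMe, TiCl4, CH2Cl2, 0 °C; aqueous HCl work-up
Reagents that add atoms: dichloromethyl methyl ether, COC(Cl)Cl; water, O
Why: Rieche formylation (electrophilic aromatic substitution); the position para to the methoxy group is the most activated and is flanked only by the methyl group, so the future C2 enters at the future C1.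

Step 3
Reactants: 3 5-isopropyl-4-methoxy-2-methylbenzaldehyde; 4 malonic acid
Product: 5 (E)-3-(5-isopropyl-4-methoxy-2-methylphenyl)prop-2-enoic acid
Conditions: pyridine, piperidine (cat.), 100 °C
Reagents that add atoms: none
Why: Knoevenagel–Doebner condensation with decarboxylation, which should give the E-cinnamic acid.

Step 4
Reactants: 5 (E)-3-(5-isopropyl-4-methoxy-2-methylphenyl)prop-2-enoic acid
Product: 6 3-(5-isopropyl-4-methoxy-2-methylphenyl)propanoic acid
Conditions: H2 (1 atm), Pd/C, EtOAc, rt
Reagents that add atoms: none
Why: Catalytic hydrogenation of a conjugated alkene; arene and acid are untouched.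

Step 5
Reactants: 6 3-(5-isopropyl-4-methoxy-2-methylphenyl)propanoic acid
Product: 8 1-diazo-4-(5-isopropyl-4-methoxy-2-methylphenyl)butan-2-one, via acid chloride 7 (not isolated)
Conditions: (COCl)2, DMF (cat.), CH2Cl2, 0 °C to rt; evaporate; CH2N2 (3 equiv), Et2O, 0 °C
Reagents that add atoms: oxalyl chloride, O=C(Cl)C(=O)Cl (chlorine of 7); diazomethane, C=[N+]=[N-]
Why: Acylation of diazomethane by an acid chloride (first half of an Arndt–Eistert sequence); excess diazomethane takes up HCl so that no chloromethyl ketone forms.

Step 6
Reactants: 8 1-diazo-4-(5-isopropyl-4-methoxy-2-methylphenyl)butan-2-one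
Product: 10 (5S)-8-methoxy-15-norguaia-1(10),6,8-trien-4-one [(8aS)-6-methoxy-4-methyl-7-isopropyl-3,8a-dihydroazulen-1(2H)-one], via norcaradiene 9 (not isolated)
Conditions: [Cu(MeCN)4]PF6 (5 mol %), (R,R)-Ph-BOX [(4R,4'R)-2,2'-(propane-2,2-diyl)bis(4-phenyl-4,5-dihydrooxazole)] (6 mol %), NaB[3,5-(CF3)2C6H3]4 (6 mol %), CH2Cl2, 40 °C, slow addition of 8
Reagents that add atoms: none
Why: The monovalent copper–bis(oxazoline) complex takes nitrogen from 8 and forms an electrophilic carbenoid at C5, which adds across the C1–C6 bond of the arene; this is the intramolecular Büchner reaction, and the closest known case is the enantioselective copper–bis(oxazoline) cyclisation of 1-diazo-4-arylbutan-2-ones to azulenones. The five-membered ring (C1–C2–C3–C4–C5) closes in a 5-exo sense as the tethered carbenoid cyclopropanates the ipso/ortho bond and gives norcaradiene 9. The seven-membered ring then forms by thermal disrotatory 6π electrocyclic opening of the C1–C6 cyclopropane bond of 9, so the benzene ring is expanded by the one carbon C5 and the methoxy group ends as a dienol ether, a masked C8 ketone. The single new stereocentre C5 is set by the ligand, which decides the face of the arene to which the carbenoid is delivered. The step needs site selectivity for the C1–C6 bond over the C1–C10 bond, secured by the ortho methyl group on C10, and chemoselectivity for cyclopropanation over aromatic substitution to a 2-tetralone, helped by the weakly coordinating borate counter-ion and by C6 being meta to the methoxy group. Because H5 is α to the ketone and doubly allylic, 10 is not stored but reduced at once in step 7.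

Step 7
Reactants: 10 (5S)-8-methoxy-15-norguaia-1(10),6,8-trien-4-one
Product: 11 (4R,5S)-8-methoxy-15-norguaia-1(10),6,8-trien-4-ol (4α-OH, 5β-H)
Conditions: NaBH4, CeCl3·7H2O, MeOH–THF, −78 °C
Reagents that add atoms: none
Why: Luche 1,2-reduction of an isolated cyclopentanone, fast and barely basic, so C5 should not enolise; hydride is expected to enter from the H5 face, away from the folded seven-membered ring, giving the 4α-alcohol. This fixes C5 and installs the directing group for step 9; any C4 epimer is removed by chromatography, since it would lead to the antipode of 15.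

Step 8
Reactants: 11 (4R,5S)-8-methoxy-15-norguaia-1(10),6,8-trien-4-ol
Product: 12 (4R,5S)-4-hydroxy-15-norguaia-1(10),6-dien-8-one
Conditions: oxalic acid (aq.), THF, 0 °C
Reagents that add atoms: water, O
Why: Mild hydrolysis of a dienol ether: kinetic protonation at C9 and capture of the oxocarbenium ion by water should give the β,γ-unsaturated ketone, as in the oxalic acid hydrolysis of Birch dienol ethers; C1=C10 stays out of conjugation and C5 keeps its configuration.

Step 9
Reactants: 12 (4R,5S)-4-hydroxy-15-norguaia-1(10),6-dien-8-one
Product: 13 1α,10α-epoxy-4α-hydroxy-15-nor-5βH-guai-6-en-8-one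
Conditions: VO(acac)2 (5 mol %), t-BuOOH, CH2Cl2, 0 °C to rt
Reagents that add atoms: tert-butyl hydroperoxide, CC(C)(C)OO
Why: Hydroxyl-directed epoxidation of a homoallylic alcohol: the C4 vanadate should deliver oxygen to the α face of the electron-rich tetrasubstituted C1=C10 bond, syn to the hydroxyl, while the enone C6=C7 is inert; this sets C10 (oxygen α). The product is kept away from base and used directly.

Step 10
Reactants: 13 1α,10α-epoxy-4α-hydroxy-15-nor-5βH-guai-6-en-8-one
Product: 15 (10R)-10-hydroxy-15-norguaia-1(5),6-diene-4,8-dione (10α-OH), via epoxy diketone 14 (not isolated)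
Conditions: Dess–Martin periodinane, NaHCO3, CH2Cl2, 0 °C; then Et3N (0.2 equiv), 0 °C
Reagents that add atoms: none
Why: Oxidation gives a β,γ-epoxy ketone whose H5 (α to the C4 ketone and vinylogously activated through C6=C7–C8=O) is removed by a weak base; E1cB opening of the C1–O bond should give the γ-hydroxy enone and leave C10 as the only stereocentre. Triethylamine is too weak to enolise C8 towards C9, which would open the epoxide the other way or dehydrate 15 to a tropone.

Step 11
Reactants: 15 (10R)-10-hydroxy-15-norguaia-1(5),6-diene-4,8-dione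
Product: 16 (8R,10R)-8,10-dihydroxy-15-norguaia-1(5),6-dien-4-one (8β-OH, 10α-OH)
Conditions: Me4NBH(OAc)3, MeCN–AcOH, −20 °C
Reagents that add atoms: none
Why: Evans–Saksena reduction: the C10 hydroxyl binds boron and delivers hydride to the α face of the C8 carbonyl, which should give the 1,3-trans diol (8β-OH); the C4 ketone has no hydroxyl in a 1,3-relationship and is not reduced by the acetoxyborohydride.

Step 12
Reactants: 17 isovanillic acid (3-hydroxy-4-methoxybenzoic acid)
Product: 19 4-methoxy-3-(triisopropylsilyloxy)benzoic acid, via bis-silyl derivative 18 (not isolated)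
Conditions: i-Pr3SiCl (2.2 equiv), imidazole, DMF, rt; then AcOH, THF–H2O, rt
Reagents that add atoms: chlorotriisopropylsilane, CC(C)[Si](Cl)(C(C)C)C(C)C
Why: Silylation of phenol and acid, then selective hydrolysis of the much more labile silyl ester; the triisopropylsilyl aryl ether is chosen because it withstands DBU, amide bases and organozinc reagents and falls to fluoride.

Step 13
Reactants: 16 (8R,10R)-8,10-dihydroxy-15-norguaia-1(5),6-dien-4-one; 19 4-methoxy-3-(triisopropylsilyloxy)benzoic acid
Product: 20 (8R,10R)-10-hydroxy-4-oxo-15-norguaia-1(5),6-dien-8-yl 4-methoxy-3-(triisopropylsilyloxy)benzoate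
Conditions: EDC·HCl, DMAP, CH2Cl2, 0 °C to rt
Reagents that add atoms: none
Why: Steglich esterification; only the secondary allylic C8 hydroxyl should be acylated, the tertiary C10 hydroxyl being inert under these conditions.

Step 14
Reactants: 20 (8R,10R)-10-hydroxy-4-oxo-15-norguaia-1(5),6-dien-8-yl 4-methoxy-3-(triisopropylsilyloxy)benzoate
Product: 22 (1R,5S,7R,8R,10R)-10-hydroxy-4-oxo-15-norguaian-8-yl 4-methoxy-3-(triisopropylsilyloxy)benzoate (1αH,5βH,7αH), via cis-fused ketone 21 (not isolated)
Conditions: H2 (1–10 bar), [Ir(cod)(PCy3)(py)]PF6 (10 mol %), CH2Cl2, rt; then DBU, toluene, rt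
Reagents that add atoms: none
Why: Hydroxyl-directed hydrogenation: the C10 hydroxyl binds the cationic iridium and both C=C bonds of the cross-conjugated diene should take up hydrogen from the α face, which is also the open face because the C10 methyl and the C8 aroyloxy group lie on the β face; this sets H1 and H7 α (isopropyl cis to the ester). DBU then epimerises C5 next to the C4 ketone to the trans-fused hydroazulenone, expected to be the more stable isomer.

Step 15
Reactants: 22 (1R,5S,7R,8R,10R)-10-hydroxy-4-oxo-15-norguaian-8-yl 4-methoxy-3-(triisopropylsilyloxy)benzoate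
Product: 23 (1R,5S,7R,8R,10R)-4-oxo-10-(trimethylsilyloxy)-15-norguaian-8-yl 4-methoxy-3-(triisopropylsilyloxy)benzoate
Conditions: 1-(trimethylsilyl)imidazole, CH2Cl2, rt
Reagents that add atoms: 1-(trimethylsilyl)imidazole, C[Si](C)(C)n1ccnc1
Why: Silylation of a tertiary alcohol under neutral conditions that do not enolise the ketone; it keeps the alkoxide out of the next step.

Step 16
Reactants: 23 (1R,5S,7R,8R,10R)-4-oxo-10-(trimethylsilyloxy)-15-norguaian-8-yl 4-methoxy-3-(triisopropylsilyloxy)benzoate
Product: 24 (1R,5S,7R,8R,10R)-4-(trifluoromethylsulfonyloxy)-10-(trimethylsilyloxy)-15-norguai-3-en-8-yl 4-methoxy-3-(triisopropylsilyloxy)benzoate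
Conditions: KN(SiMe3)2, THF, −78 °C; PhNTf2, −78 to −20 °C
Reagents that add atoms: N-phenylbis(trifluoromethanesulfonimide), O=S(=O)(N(c1ccccc1)S(=O)(=O)C(F)(F)F)C(F)(F)F
Why: Kinetic deprotonation of the 2-substituted cyclopentanone at the methylene C3, not the ring-fusion methine C5, and O-sulfonylation should give the C3=C4 enol triflate and leave C5 untouched; the benzoate has no α-hydrogen.

Step 17
Reactants: 24 (1R,5S,7R,8R,10R)-4-(trifluoromethylsulfonyloxy)-10-(trimethylsilyloxy)-15-norguai-3-en-8-yl 4-methoxy-3-(triisopropylsilyloxy)benzoate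
Product: 26 (1R,5S,7R,8R,10R)-10-hydroxyguai-3-en-8-yl 4-methoxy-3-(triisopropylsilyloxy)benzoate, via trimethylsilyl ether 25 (not isolated)
Conditions: MeZnCl, Pd(PPh3)4 (5 mol %), THF, rt; then citric acid, MeOH, 0 °C
Reagents that add atoms: methylzinc chloride, C[Zn]Cl
Why: Negishi coupling of an enol triflate under zerovalent palladium puts the methyl on C4 without moving the alkene and tolerates ester and silyl ethers; mild acid methanolysis then removes only the tertiary trimethylsilyl ether.

Step 18
Reactants: 26 (1R,5S,7R,8R,10R)-10-hydroxyguai-3-en-8-yl 4-methoxy-3-(triisopropylsilyloxy)benzoate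
Product: 27 (1R,3R,4S,5S,7R,8R,10R)-3,4-epoxy-10-hydroxyguaian-8-yl 4-methoxy-3-(triisopropylsilyloxy)benzoate (3α,4α-epoxide)
Conditions: VO(acac)2 (5 mol %), t-BuOOH, CH2Cl2, 0 °C to rt
Reagents that add atoms: tert-butyl hydroperoxide, CC(C)(C)OO
Why: Hydroxyl-directed epoxidation of a bishomoallylic alcohol: the C10 vanadate should deliver oxygen to the α face of the trisubstituted C3=C4 bond, setting C3 and C4. The α-hydroxyl cannot reach the back side of either C–O bond, so the epoxy alcohol should not cyclise.

Step 19
Reactants: 27 (1R,3R,4S,5S,7R,8R,10R)-3,4-epoxy-10-hydroxyguaian-8-yl 4-methoxy-3-(triisopropylsilyloxy)benzoate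
Product: 28 (1R,3R,4S,5S,7R,8R,10R)-3,4-epoxy-10-hydroxyguaian-8-yl 3-hydroxy-4-methoxybenzoate (CNP0264062.2)
Conditions: Bu4NF, AcOH, THF, 0 °C
Reagents that add atoms: none
Why: Fluoride cleavage of the aryl silyl ether, buffered with acetic acid so that the phenoxide does not attack the ester and the epoxide is not opened.

## Compound list

1 | thymol | Cc1ccc(C(C)C)c(O)c1 | starting material
2 | thymol methyl ether | COc1cc(C)ccc1C(C)C | intermediate
3 | 5-isopropyl-4-methoxy-2-methylbenzaldehyde | COc1cc(C)c(C=O)cc1C(C)C | intermediate
4 | malonic acid | OC(=O)CC(=O)O | starting material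
5 | (E)-3-(5-isopropyl-4-methoxy-2-methylphenyl)prop-2-enoic acid | COc1cc(C)c(/C=C/C(=O)O)cc1C(C)C | intermediate
6 | 3-(5-isopropyl-4-methoxy-2-methylphenyl)propanoic acid | COc1cc(C)c(CCC(=O)O)cc1C(C)C | intermediate
7 | 3-(5-isopropyl-4-methoxy-2-methylphenyl)propanoyl chloride | COc1cc(C)c(CCC(=O)Cl)cc1C(C)C | intermediate
8 | 1-diazo-4-(5-isopropyl-4-methoxy-2-methylphenyl)butan-2-one | COc1cc(C)c(CCC(=O)C=[N+]=[N-])cc1C(C)C | intermediate
9 | norcaradiene valence isomer of 10 (cyclopropane C1–C5–C6) | COC1=C(C(C)C)[C@H]2[C@@H]3C(=O)CC[C@]23C(C)=C1 | intermediate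
10 | (5S)-8-methoxy-15-norguaia-1(10),6,8-trien-4-one | COC1=CC(C)=C2CCC(=O)[C@H]2C=C1C(C)C | intermediate
11 | (4R,5S)-8-methoxy-15-norguaia-1(10),6,8-trien-4-ol | COC1=CC(C)=C2CC[C@@H](O)[C@H]2C=C1C(C)C | intermediate
12 | (4R,5S)-4-hydroxy-15-norguaia-1(10),6-dien-8-one | O=C1CC(C)=C2CC[C@@H](O)[C@H]2C=C1C(C)C | intermediate
13 | 1α,10α-epoxy-4α-hydroxy-15-nor-5βH-guai-6-en-8-one | O=C1C[C@@]2(C)O[C@]23CC[C@@H](O)[C@H]3C=C1C(C)C | intermediate
14 | 1α,10α-epoxy-15-nor-5βH-guai-6-ene-4,8-dione | O=C1C[C@@]2(C)O[C@]23CCC(=O)[C@H]3C=C1C(C)C | intermediate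
15 | (10R)-10-hydroxy-15-norguaia-1(5),6-diene-4,8-dione | O=C1C[C@@](C)(O)C2=C(C(=O)CC2)C=C1C(C)C | intermediate
16 | (8R,10R)-8,10-dihydroxy-15-norguaia-1(5),6-dien-4-one | O[C@@H]1C[C@@](C)(O)C2=C(C(=O)CC2)C=C1C(C)C | intermediate
17 | isovanillic acid | COc1ccc(C(=O)O)cc1O | starting material
18 | triisopropylsilyl 4-methoxy-3-(triisopropylsilyloxy)benzoate | COc1ccc(C(=O)O[Si](C(C)C)(C(C)C)C(C)C)cc1O[Si](C(C)C)(C(C)C)C(C)C | intermediate
19 | 4-methoxy-3-(triisopropylsilyloxy)benzoic acid | COc1ccc(C(=O)O)cc1O[Si](C(C)C)(C(C)C)C(C)C | intermediate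
20 | (8R,10R)-10-hydroxy-4-oxo-15-norguaia-1(5),6-dien-8-yl 4-methoxy-3-(triisopropylsilyloxy)benzoate | COc1ccc(C(=O)O[C@@H]2C[C@@](C)(O)C3=C(C(=O)CC3)C=C2C(C)C)cc1O[Si](C(C)C)(C(C)C)C(C)C | intermediate
21 | (1R,5R,7R,8R,10R)-10-hydroxy-4-oxo-15-norguaian-8-yl 4-methoxy-3-(triisopropylsilyloxy)benzoate (cis-fused, 1αH,5αH) | COc1ccc(C(=O)O[C@@H]2C[C@@](C)(O)[C@@H]3CCC(=O)[C@@H]3C[C@@H]2C(C)C)cc1O[Si](C(C)C)(C(C)C)C(C)C | intermediate
22 | (1R,5S,7R,8R,10R)-10-hydroxy-4-oxo-15-norguaian-8-yl 4-methoxy-3-(triisopropylsilyloxy)benzoate (trans-fused, 1αH,5βH) | COc1ccc(C(=O)O[C@@H]2C[C@@](C)(O)[C@@H]3CCC(=O)[C@H]3C[C@@H]2C(C)C)cc1O[Si](C(C)C)(C(C)C)C(C)C | intermediate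
23 | (1R,5S,7R,8R,10R)-4-oxo-10-(trimethylsilyloxy)-15-norguaian-8-yl 4-methoxy-3-(triisopropylsilyloxy)benzoate | COc1ccc(C(=O)O[C@@H]2C[C@@](C)(O[Si](C)(C)C)[C@@H]3CCC(=O)[C@H]3C[C@@H]2C(C)C)cc1O[Si](C(C)C)(C(C)C)C(C)C | intermediate
24 | (1R,5S,7R,8R,10R)-4-(trifluoromethylsulfonyloxy)-10-(trimethylsilyloxy)-15-norguai-3-en-8-yl 4-methoxy-3-(triisopropylsilyloxy)benzoate | COc1ccc(C(=O)O[C@@H]2C[C@@](C)(O[Si](C)(C)C)[C@@H]3CC=C(OS(=O)(=O)C(F)(F)F)[C@H]3C[C@@H]2C(C)C)cc1O[Si](C(C)C)(C(C)C)C(C)C | intermediate
25 | (1R,5S,7R,8R,10R)-10-(trimethylsilyloxy)guai-3-en-8-yl 4-methoxy-3-(triisopropylsilyloxy)benzoate | COc1ccc(C(=O)O[C@@H]2C[C@@](C)(O[Si](C)(C)C)[C@@H]3CC=C(C)[C@H]3C[C@@H]2C(C)C)cc1O[Si](C(C)C)(C(C)C)C(C)C | intermediate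
26 | (1R,5S,7R,8R,10R)-10-hydroxyguai-3-en-8-yl 4-methoxy-3-(triisopropylsilyloxy)benzoate | COc1ccc(C(=O)O[C@@H]2C[C@@](C)(O)[C@@H]3CC=C(C)[C@H]3C[C@@H]2C(C)C)cc1O[Si](C(C)C)(C(C)C)C(C)C | intermediate
27 | (1R,3R,4S,5S,7R,8R,10R)-3,4-epoxy-10-hydroxyguaian-8-yl 4-methoxy-3-(triisopropylsilyloxy)benzoate | COc1ccc(C(=O)O[C@@H]2C[C@@](C)(O)[C@@H]3C[C@H]4O[C@@]4(C)[C@H]3C[C@@H]2C(C)C)cc1O[Si](C(C)C)(C(C)C)C(C)C | intermediate
28 | (1R,3R,4S,5S,7R,8R,10R)-3,4-epoxy-10-hydroxyguaian-8-yl 3-hydroxy-4-methoxybenzoate | COc1ccc(C(=O)O[C@@H]2C[C@@](C)(O)[C@@H]3C[C@H]4O[C@@]4(C)[C@H]3C[C@@H]2C(C)C)cc1O | target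

## Step count and least certain steps

Total: 19 steps. Longest linear sequence: 18 steps (thymol 1 to 28, steps 1–11 and 13–19); step 12 is a one-step branch.

**Step 6 (key step).** Most likely to fail is face discrimination on this trisubstituted arene, followed by loss of the C5 configuration through enolisation before the ketone is reduced. Addition to the methyl-bearing bond or aromatic substitution would lower the yield but not the logic. Since C5 is the only source of absolute configuration, partial selectivity carries through to 15.

Fallback, from 11 of insufficient enantiomeric purity (or racemic, made with an achiral bis(oxazoline)), returning to 11: esterification with (S)-2-methoxy-2-phenylacetic acid (DCC, DMAP) gives the (S)-2-methoxy-2-phenylacetate of (4R,5S)-11 F1 and the diastereomeric ester of the antipodal alcohol F2. These are separated by chromatography or crystallisation, and methanolysis of F1 (K2CO3, MeOH) returns enantiopure 11.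

**Step 8.** Under acid the C1=C10 bond may drift into conjugation with the new C8 ketone, or C5 may be lost through a dienol. In the following steps C9, now α to a ketone, offers a second way to open the epoxide and a way to dehydrate 15 to a tropone.

Fallback, from 11, returning at 15: acetal exchange with ethane-1,2-diol and pyridinium p-toluenesulfonate in CH2Cl2 at 0 °C gives the C8 ethylene ketal of 12 F3, in which C9 is not acidic. Directed epoxidation as in step 9 gives the 1α,10α-epoxy ketal F4. Dess–Martin oxidation and triethylamine give the γ-hydroxy enone ketal F5, and pyridinium p-toluenesulfonate in wet acetone releases the C8 ketone to give 15.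

**Step 14.** Hydrogen may be delivered to C7 from the β face if the ester carbonyl outcompetes the C10 hydroxyl as a ligand for iridium. The tetrasubstituted enone bond may resist reduction, or the cis/trans equilibrium at C5 may be less one-sided than expected.

Fallback, from 15, returning at 22:
- Chelation-controlled 1,3-syn reduction (Et2BOMe, NaBH4, THF–MeOH, −78 °C) gives the 8α,10α-dihydroxy dienone F6.
- With both hydroxyls on the α face, hydrogenation over [Ir(cod)(PCy3)(py)]PF6 gives the cis-fused 8α,10α-dihydroxy ketone F7, which DBU equilibrates to the trans-fused 8α,10α-dihydroxy ketone F8.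
- Dess–Martin oxidation of the secondary alcohol gives the 10α-hydroxy-4,8-dione F9.
- Me4NBH(OAc)3 delivers hydride from the α face, anti to the now fixed β-isopropyl group, to give the 8β,10α-dihydroxy ketone F10.
- Esterification with 19 as in step 13 returns 22.

**Step 18.** The bishomoallylic hydroxyl may direct poorly, so that attack on the β face competes and the wrong epoxide forms.

## Further compounds

F1 | step 6 | (S)-2-methoxy-2-phenylacetate of (4R,5S)-11 | COC1=CC(C)=C2CC[C@@H](OC(=O)[C@@H](OC)c3ccccc3)[C@H]2C=C1C(C)C
F2 | step 6 | (S)-2-methoxy-2-phenylacetate of (4S,5R)-11 | COC1=CC(C)=C2CC[C@H](OC(=O)[C@@H](OC)c3ccccc3)[C@@H]2C=C1C(C)C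
F3 | step 8 | C8 ethylene ketal of 12 | O1CCOC12CC(C)=C3CC[C@@H](O)[C@H]3C=C2C(C)C
F4 | step 8 | C8 ethylene ketal of 13 | O1CCOC12C[C@@]3(C)O[C@]34CC[C@@H](O)[C@H]4C=C2C(C)C
F5 | step 8 | C8 ethylene ketal of 15 | O1CCOC12C[C@@](C)(O)C3=C(C(=O)CC3)C=C2C(C)C
F6 | step 14 | (8S,10R)-8,10-dihydroxy-15-norguaia-1(5),6-dien-4-one (8α-OH, 10α-OH) | O[C@H]1C[C@@](C)(O)C2=C(C(=O)CC2)C=C1C(C)C
F7 | step 14 | 8α,10α-dihydroxy-15-nor-1αH,5αH,7αH-guaian-4-one (cis-fused) | O[C@H]2C[C@@](C)(O)[C@@H]3CCC(=O)[C@@H]3C[C@@H]2C(C)C
F8 | step 14 | 8α,10α-dihydroxy-15-nor-1αH,5βH,7αH-guaian-4-one (trans-fused) | O[C@H]2C[C@@](C)(O)[C@@H]3CCC(=O)[C@H]3C[C@@H]2C(C)C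
F9 | step 14 | 10α-hydroxy-15-nor-1αH,5βH,7αH-guaiane-4,8-dione | O=C2C[C@@](C)(O)[C@@H]3CCC(=O)[C@H]3C[C@@H]2C(C)C
F10 | step 14 | 8β,10α-dihydroxy-15-nor-1αH,5βH,7αH-guaian-4-one | O[C@@H]2C[C@@](C)(O)[C@@H]3CCC(=O)[C@H]3C[C@@H]2C(C)C
A1 | alternative 1 | cyclopent-2-en-1-one | O=C1CCC=C1
A2 | alternative 1 | 1-bromo-3-methylbut-2-ene | CC(C)=CCBr
A3 | alternative 1 | trans-3-(1-ethoxyvinyl)-2-(3-methylbut-2-en-1-yl)cyclopentan-1-one | O=C1CC[C@@H](C(=C)OCC)[C@@H]1CC=C(C)C
A4 | alternative 2 | 3-[trans-2-methyl-5-(prop-1-en-2-yl)cyclopent-2-en-1-yl]-2-(propan-2-yl)propanal | O=C[C@@H](C(C)C)C[C@@H]1C(C)=CC[C@H]1C(C)=C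
A5 | alternative 2 | 1αH,5βH-guaia-3,10(14)-dien-8β-ol | O[C@@H]1CC(=C)[C@@H]2CC=C(C)[C@H]2C[C@@H]1C(C)C
A6 | alternative 3 | ethyl buta-2,3-dienoate | CCOC(=O)C=C=C
A7 | alternative 3 | (E)-7-methyl-6-methylideneoct-3-en-2-one | CC(=O)/C=C/CC(=C)C(C)C
A8 | alternative 3 | ethyl trans-4-acetyl-5-[2-(propan-2-yl)prop-2-en-1-yl]cyclopent-1-ene-1-carboxylate | CCOC(=O)C1=CC[C@@H](C(C)=O)[C@@H]1CC(=C)C(C)C
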